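**Retrosynthetic overview**
1. Target 17 ⇐ methyl ester 16; the only ring (ring A, the 1,2-dioxane) is closed by C3–O bond formation, an intramolecular peroxy-Michael addition of a C6 tertiary hydroperoxide onto the (E)-enoate.
2. The C6–O bond comes from cobalt-catalysed hydroperoxysilylation of the 1,1-disubstituted alkene of tetraene ester 13.
3. 13 ⇐ C5–C6 Negishi coupling of enol triflate 8 with the zinc reagent from bromo ester 9 (brings C4), then one-pot reduction/olefination (C2=C3).
4. 8 ⇐ methyl ketone 7 ⇐ rhodium-catalysed asymmetric 1,4-alkenylation of pent-3-en-2-one (C8–C9 bond, sets C8) with the alkenylborane from alkyne 4.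
5. 4 ⇐ aldehyde 3 ⇐ organocatalytic styryl addition to crotonaldehyde (sets C12).

Assumption: the senses of induction quoted for the catalyst-controlled steps 1 and 3 follow the usual models; if one proves opposite, the catalyst antipode is used.

Atom labels C1–C14 follow the acid chain (C1 = CO2H, C3 and C6 = ring carbons bearing O, C14 = CHPh).

**Step 1**
Reactants: 1 (E)-but-2-enal; 2 potassium trifluoro[(E)-2-phenylethenyl]borate
Product: 3 (3S,4E)-3-methyl-5-phenylpent-4-enal
Conditions: (2R,5R)-5-benzyl-2-tert-butyl-3-methylimidazolidin-4-one·HCl (20 mol%), HF (48% aq, 1 equiv), 1 (3 equiv), DME, −20 °C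
Reagents that add atoms: none
Why: Iminium-catalysed conjugate vinylation with a trifluoroborate (MacMillan type); the catalyst shields one face of the (E)-iminium ion so the styryl group adds to the β-carbon to set C12 as S, the (2S,5S) catalyst giving the R series in related additions to crotonaldehyde.

**Step 2**
Reactants: 3
Product: 4 [(1E,3S)-3-methylhex-1-en-5-yn-1-yl]benzene
Conditions: dimethyl (1-diazo-2-oxopropyl)phosphonate, K2CO3, MeOH, 0 °C to rt
Reagents that add atoms: dimethyl (1-diazo-2-oxopropyl)phosphonate, COP(=O)(OC)C(=[N+]=[N-])C(C)=O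
Why: Ohira–Bestmann (Seyferth–Gilbert) homologation of the aldehyde to the terminal alkyne; the stereocentre is β to the carbonyl and is not touched.

**Step 3**
Reactants: 4; 5 (E)-pent-3-en-2-one
Product: 7 (4R,5E,8S,9E)-4,8-dimethyl-10-phenyldeca-5,9-dien-2-one, via alkenylcatecholborane 6 (not isolated)
Conditions: catecholborane, THF, 70 °C; then 5 (3 equiv), Rh(acac)(C2H4)2 (3 mol%), (S)-BINAP, Et3N, dioxane/H2O 10:1, 100 °C
Reagents that add atoms: none
Why: Syn anti-Markovnikov hydroboration of the alkyne gives the (E)-alkenylborane, and Hayashi–Miyaura rhodium-catalysed asymmetric 1,4-addition transfers it to one enantioface of the (E)-enone to set C8 as R under ligand control.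

**Step 4**
Reactants: 7
Product: 8 (4R,5E,8S,9E)-4,8-dimethyl-10-phenyldeca-1,5,9-trien-2-yl trifluoromethanesulfonate
Conditions: PhNTf2, KN(SiMe3)2 (slow addition, internal quench), THF, −78 °C
Reagents that add atoms: N-phenylbis(trifluoromethanesulfonimide), O=S(=O)(N(c1ccccc1)S(=O)(=O)C(F)(F)F)C(F)(F)F
Why: Kinetic deprotonation of the methyl ketone at CH3 (the CH2 side is β-branched) and O-triflation of the terminal enolate gives the 1,1-disubstituted enol triflate.

**Step 5**
Reactants: 8; 9 methyl (2R)-3-bromo-2-methylpropanoate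
Product: 11 methyl (2S,6R,7E,10S,11E)-2,6,10-trimethyl-4-methylidene-12-phenyldodeca-7,11-dienoate, via alkylzinc bromide 10 (not isolated)
Conditions: 9, Zn dust, LiCl, THF, 40 °C; then 8, Pd(PPh3)4 (5 mol%), THF, 50 °C
Reagents that add atoms: none
Why: Zinc insertion followed by Negishi sp3–sp2 coupling forms C5–C6; the centre of 9 is β to zinc and is carried over unchanged as C4 (the R to S change is only a priority change).

**Step 6**
Reactants: 11
Product: 13 methyl (2E,4S,8R,9E,12S,13E)-4,8,12-trimethyl-6-methylidene-14-phenyltetradeca-2,9,13-trienoate, via aldehyde 12 (not isolated)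
Conditions: i-Bu2AlH (1.1 equiv), CH2Cl2, −78 °C; then (MeO)2P(O)CH2CO2Me/NaH in THF, −78 °C to rt
Reagents that add atoms: trimethyl phosphonoacetate, COC(=O)CP(=O)(OC)OC
Why: Partial reduction to the aluminium hemiacetal and in situ Horner–Wadsworth–Emmons olefination gives the (E)-enoate without isolating the epimerisable α-methyl aldehyde.

**Step 7**
Reactants: 13
Product: 14 methyl (2E,4S,8R,9E,12S,13E)-4,6,8,12-tetramethyl-14-phenyl-6-[(triethylsilyl)peroxy]tetradeca-2,9,13-trienoate as a 6S/6R epimer pair
Conditions: Co(thd)2 (10 mol%; thd = 2,2,6,6-tetramethylheptane-3,5-dionate), O2 (1 atm), Et3SiH (2 equiv), ClCH2CH2Cl, rt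
Reagents that add atoms: dioxygen, O=O; triethylsilane, CC[SiH](CC)CC
Why: Mukaiyama–Isayama hydroperoxysilylation (hydrogen-atom transfer from a cobalt hydride to the electron-rich 1,1-disubstituted alkene, O2 capture of the tertiary radical) forms the C6–O bond ahead of the enoate, the internal alkene and the β-alkylstyrene, and because the radical is acyclic both C6 epimers form (about 1:1) and are sorted in step 8.

**Step 8**
Reactants: 14
Product: 16 methyl 2-[(3S,4S,6S)-6-[(2R,3E,6S,7E)-2,6-dimethyl-8-phenylocta-3,7-dien-1-yl]-4,6-dimethyl-1,2-dioxan-3-yl]acetate, via hydroperoxide 15 (not isolated)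
Conditions: HCl (cat.), MeOH, 0 °C, then evaporation; then chiral bifunctional iminophosphorane–thiourea catalyst (BIMP type: tris(4-methoxyphenyl)iminophosphorane on a tert-leucine-derived 3,5-bis(trifluoromethyl)phenylthiourea, 10 mol%, the enantiomer that gives 16 being chosen by trial), toluene, −20 °C, stopped near 50% conversion; chromatography
Reagents that add atoms: none
Why: Proposed new method: a catalyst-controlled, diastereomer-selective intramolecular peroxy-Michael addition (6-exo-trig) in which the iminophosphorane deprotonates the tertiary OOH to a tight chiral ion pair while the thiourea binds the ester carbonyl, so C3–O forms through a chair with the C4 methyl equatorial and the enoate arm axial (3S, 3,4-cis), and, because the catalyst cation sits next to C6, the epimer that presents its methyl group in the equatorial site (6S) should close fast while the 6R hydroperoxide is left behind and removed; the closest known reactions are the amine/trifluoroethanol peroxy-Michael closure of δ-hydroperoxy enoates and the iminophosphorane-catalysed enantioselective oxa-Michael addition of alcohols to unactivated enoates.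

**Step 9**
Reactants: 16
Product: 17 2-[(3S,4S,6S)-6-[(2R,3E,6S,7E)-2,6-dimethyl-8-phenylocta-3,7-dien-1-yl]-4,6-dimethyl-1,2-dioxan-3-yl]acetic acid
Conditions: LiOH, THF/H2O 3:1, 0 °C; then 1 M HCl to pH 3
Reagents that add atoms: lithium hydroxide, [Li+].[OH-]
Why: Saponification of the methyl ester under cold, mild conditions that dialkyl peroxides of this type tolerate; no stereocentre is touched.

**Compound list**
1 | (E)-but-2-enal | C/C=C/C=O | starting material
2 | potassium trifluoro[(E)-2-phenylethenyl]borate | [K+].F[B-](F)(F)/C=C/c1ccccc1 | starting material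
3 | (3S,4E)-3-methyl-5-phenylpent-4-enal | C[C@H](/C=C/c1ccccc1)CC=O | intermediate
4 | [(1E,3S)-3-methylhex-1-en-5-yn-1-yl]benzene | C[C@H](/C=C/c1ccccc1)CC#C | intermediate
5 | (E)-pent-3-en-2-one | C/C=C/C(C)=O | starting material
6 | 2-[(1E,4S,5E)-4-methyl-6-phenylhexa-1,5-dien-1-yl]-1,3,2-benzodioxaborole | C[C@H](/C=C/c1ccccc1)C/C=C/B1Oc2ccccc2O1 | intermediate
7 | (4R,5E,8S,9E)-4,8-dimethyl-10-phenyldeca-5,9-dien-2-one | C[C@H](/C=C/c1ccccc1)C/C=C/[C@H](C)CC(C)=O | intermediate
8 | (4R,5E,8S,9E)-4,8-dimethyl-10-phenyldeca-1,5,9-trien-2-yl trifluoromethanesulfonate | C[C@H](/C=C/c1ccccc1)C/C=C/[C@H](C)CC(=C)OS(=O)(=O)C(F)(F)F | intermediate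
9 | methyl (2R)-3-bromo-2-methylpropanoate | BrC[C@H](C)C(=O)OC | starting material
10 | bromo[(2R)-3-methoxy-2-methyl-3-oxopropyl]zinc | Br[Zn]C[C@H](C)C(=O)OC | intermediate
11 | methyl (2S,6R,7E,10S,11E)-2,6,10-trimethyl-4-methylidene-12-phenyldodeca-7,11-dienoate | C[C@H](/C=C/c1ccccc1)C/C=C/[C@H](C)CC(=C)C[C@H](C)C(=O)OC | intermediate
12 | (2S,6R,7E,10S,11E)-2,6,10-trimethyl-4-methylidene-12-phenyldodeca-7,11-dienal | C[C@H](/C=C/c1ccccc1)C/C=C/[C@H](C)CC(=C)C[C@H](C)C=O | intermediate
13 | methyl (2E,4S,8R,9E,12S,13E)-4,8,12-trimethyl-6-methylidene-14-phenyltetradeca-2,9,13-trienoate | C[C@H](/C=C/c1ccccc1)C/C=C/[C@H](C)CC(=C)C[C@H](C)/C=C/C(=O)OC | intermediate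
14 | methyl (2E,4S,8R,9E,12S,13E)-4,6,8,12-tetramethyl-14-phenyl-6-[(triethylsilyl)peroxy]tetradeca-2,9,13-trienoate (6S/6R pair, C6 left open in the SMILES) | C[C@H](/C=C/c1ccccc1)C/C=C/[C@H](C)CC(C)(OO[Si](CC)(CC)CC)C[C@H](C)/C=C/C(=O)OC | intermediate
15 | methyl (2E,4S,8R,9E,12S,13E)-6-hydroperoxy-4,6,8,12-tetramethyl-14-phenyltetradeca-2,9,13-trienoate (6S/6R pair; the 6S epimer is the one that closes) | C[C@H](/C=C/c1ccccc1)C/C=C/[C@H](C)CC(C)(OO)C[C@H](C)/C=C/C(=O)OC | intermediate
16 | methyl 2-[(3S,4S,6S)-6-[(2R,3E,6S,7E)-2,6-dimethyl-8-phenylocta-3,7-dien-1-yl]-4,6-dimethyl-1,2-dioxan-3-yl]acetate | C[C@H](/C=C/c1ccccc1)C/C=C/[C@H](C)C[C@@]1(C)C[C@H](C)[C@H](CC(=O)OC)OO1 | intermediate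
17 | 2-[(3S,4S,6S)-6-[(2R,3E,6S,7E)-2,6-dimethyl-8-phenylocta-3,7-dien-1-yl]-4,6-dimethyl-1,2-dioxan-3-yl]acetic acid | C[C@H](/C=C/c1ccccc1)C/C=C/[C@H](C)C[C@@]1(C)C[C@H](C)[C@H](CC(=O)O)OO1 | target

**Totals and risks**
Total step count: 9. Longest linear sequence: 9 steps (1 to 17). Where each stereocentre is set: C12 in step 1, C8 in step 3, C4 from 9, C6 formed in step 7 and selected in step 8, C3 in step 8.

Step 8 (the proposed new step) is the most likely to fail. The catalyst may be degraded by the hydroperoxide, or may not distinguish the C6 epimers well enough; at best half of the material can be used.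

Step 7 is the second risk. The cobalt hydride may also attack the β-alkylstyrene (benzylic radical) or over-oxidise the diene chain. The fallback replaces the radical step by polar Markovnikov peroxymercuration. It sets out from 13: Hg(OAc)2 and H2O2 in THF at 0 °C add across the terminal alkene, which is far more reactive to oxymercuration than the 1,2-disubstituted alkenes, while the enoate is inert. The product is the β-mercurio hydroperoxide methyl (2E,4S,8R,9E,12S,13E)-6-[(acetoxymercurio)methyl]-6-hydroperoxy-4,8,12-trimethyl-14-phenyltetradeca-2,9,13-trienoate F1, again as both C6 epimers. Cold alkaline NaBH4 replaces mercury by hydrogen and the route is rejoined at 15, which enters the second operation of step 8.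

Step 3 is the third risk. Protodeboronation of 6 and the need to run with the enone in excess may erode the yield, and the ligand sense has to be confirmed. The fallback is an auxiliary-controlled cuprate addition and sets out from 4.
- Cp2Zr(H)Cl then I2 gives [(1E,3S,5E)-6-iodo-3-methylhexa-1,5-dien-1-yl]benzene F2.
- Acylation of (4S)-4-phenyl-1,3-oxazolidin-2-one with crotonyl chloride gives (4S)-3-[(E)-but-2-enoyl]-4-phenyl-1,3-oxazolidin-2-one F3.
- Iodine–lithium exchange on the iodide (t-BuLi), then MgBr2 and CuBr·SMe2, gives an alkenylcopper reagent that adds to the chelated imide on the face away from the phenyl group. The product is (4S)-3-[(3R,4E,7S,8E)-3,7-dimethyl-9-phenylnona-4,8-dienoyl]-4-phenyl-1,3-oxazolidin-2-one F4.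
- MeNH(OMe)·HCl with AlMe3 gives (3R,4E,7S,8E)-N-methoxy-N,3,7-trimethyl-9-phenylnona-4,8-dienamide F5, and MeMgBr rejoins the route at 7.

**Further compounds**
F1 | step 7 | methyl (2E,4S,8R,9E,12S,13E)-6-[(acetoxymercurio)methyl]-6-hydroperoxy-4,8,12-trimethyl-14-phenyltetradeca-2,9,13-trienoate (6S/6R pair) | C[C@H](/C=C/c1ccccc1)C/C=C/[C@H](C)CC(C[Hg]OC(C)=O)(OO)C[C@H](C)/C=C/C(=O)OC
F2 | step 3 | [(1E,3S,5E)-6-iodo-3-methylhexa-1,5-dien-1-yl]benzene | C[C@H](/C=C/c1ccccc1)C/C=C/I
F3 | step 3 | (4S)-3-[(E)-but-2-enoyl]-4-phenyl-1,3-oxazolidin-2-one | C/C=C/C(=O)N1[C@@H](c2ccccc2)COC1=O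
F4 | step 3 | (4S)-3-[(3R,4E,7S,8E)-3,7-dimethyl-9-phenylnona-4,8-dienoyl]-4-phenyl-1,3-oxazolidin-2-one | C[C@H](/C=C/c1ccccc1)C/C=C/[C@H](C)CC(=O)N1[C@@H](c2ccccc2)COC1=O
F5 | step 3 | (3R,4E,7S,8E)-N-methoxy-N,3,7-trimethyl-9-phenylnona-4,8-dienamide | C[C@H](/C=C/c1ccccc1)C/C=C/[C@H](C)CC(=O)N(C)OC
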